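**Strategy.** The target is a nearly C2-symmetric, all-R, 2,3-cis/2′,3′-cis 3,3′-bichroman-4-one. The plan cuts each ring A from its pyranone ring C at O1–C8a and C4–C4a, which leaves an aryne and a syn,syn bis(β-hydroxy amide) that carries all four stereocentres. In the key step each benzylic oxygen adds to a 3,5-bis(benzyloxy)aryne and the resulting aryl anion is acylated by the neighbouring Weinreb amide, closing both pyranone rings with retention. It exploits that C4a (acyl) lies ortho to the C5 oxygen and C8a (ether O1) meta to it, the innate polarity of a 3-alkoxyaryne. The precursor comes from an enantioselectively made exo,exo bis-γ-lactone; a final mono-O-methylation differentiates the halves.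

Key step: step 6

Remark: CIP analysis of the target gives 2R,3R,2′R,3′R, so both pyranone rings are 2,3-cis; the route is laid out for this isomer. Unit 1 is the 5,7-dihydroxy half, unit 2 the 5-hydroxy-7-methoxy half (primed locants).

Step 1
Reactants: 1 ethyl 3-(4-methoxyphenyl)-3-oxopropanoate (2 equiv)
Product: 2 diethyl 2,3-bis(4-methoxybenzoyl)butanedioate (diastereomer mixture)
Conditions: NaH (1.05 equiv), THF, 0 °C; then I2 (0.5 equiv), 0 °C → rt
Reagents that add atoms: none
Why: Oxidative homocoupling of a β-keto ester enolate (α-iodination of one enolate, SN2 displacement by a second) is a classical route to 2,3-diacylsuccinates, and the two new stereocentres stay epimerisable, so the mixture is carried on as such.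

Step 2
Reactants: 2 diethyl 2,3-bis(4-methoxybenzoyl)butanedioate
Product: 4 (3R,3aR,6R,6aR)-3,6-bis(4-methoxyphenyl)tetrahydro-1H,3H-furo[3,4-c]furan-1,4-dione, via diol diester 3 (not isolated)
Conditions: RuCl[(R,R)-TsDPEN](p-cymene) (2 mol %), HCO2H/Et3N (5:2), DMF, 40 °C; then PPTS (cat.), toluene, 60 °C
Reagents that add atoms: none
Why: Noyori–Ikariya asymmetric transfer hydrogenation with dynamic kinetic resolution should set both aryl carbinol centres R by catalyst control (aryl versus alkyl discrimination, as for acetophenone) and draw the rapidly epimerising keto ester α-carbons into the syn (like) arrangement, and only the all-R tetrad can lactonise twice to the cis-fused exo,exo dilactone, so the double γ-lactonisation also purifies the stereoisomer.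

Step 3
Reactants: 4 (3R,3aR,6R,6aR)-3,6-bis(4-methoxyphenyl)tetrahydro-1H,3H-furo[3,4-c]furan-1,4-dione
Product: 5 (2R,3R)-2,3-bis[(R)-hydroxy(4-methoxyphenyl)methyl]-N1,N4-dimethoxy-N1,N4-dimethylbutanediamide
Conditions: MeNH(OMe)·HCl (6 equiv), AlMe3 (6 equiv), CH2Cl2, 0 °C → rt; aq. potassium sodium tartrate work-up; used without storage
Reagents that add atoms: N,O-dimethylhydroxylamine hydrochloride, CNOC.Cl
Why: Weinreb aminolysis of both γ-lactones by the aluminium amide made in the flask runs under Lewis-acidic, non-basic conditions (no retro-aldol, no β-elimination), touches no stereocentre and turns each lactone into a free benzylic hydroxyl plus an N-methoxy-N-methylamide that accepts carbanions well but alkoxides poorly.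

Step 4
Reactants: 6 3,5-bis(benzyloxy)phenol
Product: 7 3,5-bis(benzyloxy)-2-bromophenol
Conditions: NBS (1.0 equiv), CH2Cl2, −78 → 0 °C
Reagents that add atoms: N-bromosuccinimide, O=C1CCC(=O)N1Br
Why: Electrophilic aromatic bromination at low temperature should go ortho to the free hydroxyl (hydrogen-bonded delivery, while the position between the two benzyloxy groups is more hindered), and any 4-bromo isomer is removed by chromatography.

Step 5
Reactants: 7 3,5-bis(benzyloxy)-2-bromophenol
Product: 10 3,5-bis(benzyloxy)-2-(trimethylsilyl)phenyl trifluoromethanesulfonate, via aryl silyl ether 8 (not isolated), via lithium silylphenoxide 9 (not isolated)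
Conditions: HMDS, THF, reflux, then evaporation; n-BuLi, THF, −78 °C; Tf2O, −78 °C → rt
Reagents that add atoms: hexamethyldisilazane, C[Si](C)(C)N[Si](C)(C)C; trifluoromethanesulfonic anhydride, O=S(=O)(OS(=O)(=O)C(F)(F)F)C(F)(F)F
Why: This is the standard one-flask route to o-silylaryl triflates: O-silylation, bromine–lithium exchange, anionic 1,3-silyl shift from oxygen to carbon (retro-Brook rearrangement) and triflation of the phenoxide.

Step 6
Reactants: 5 (2R,3R)-2,3-bis[(R)-hydroxy(4-methoxyphenyl)methyl]-N1,N4-dimethoxy-N1,N4-dimethylbutanediamide; 10 3,5-bis(benzyloxy)-2-(trimethylsilyl)phenyl trifluoromethanesulfonate (5 equiv)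
Product: 13 (2R,2′R,3R,3′R)-5,5′,7,7′-tetrakis(benzyloxy)-2,2′-bis(4-methoxyphenyl)-[3,3′-bichromane]-4,4′-dione, via aryne 11 (not isolated), via monochromanone hydroxy amide 12 (not isolated)
Conditions: KF (10 equiv), 18-crown-6 (10 equiv), THF, 0 °C → rt; 10 added slowly to 5 and the fluoride
Reagents that add atoms: none
Why: Proposed new method: fluoride converts 10 into aryne 11, each benzylic alkoxide (or fluoride-bound hydroxyl) of 5 adds to the aryne carbon remote from the C3 benzyloxy group (making O1–C8a), and the aryl anion so formed, ortho to that benzyloxy group, attacks the β-N-methoxy-N-methylamide and expels the amide nitrogen (making C4–C4a), first on one half (12) and then on the other. The closest known reaction types are the fluoride-triggered annulation of arynes by methyl salicylates to xanthones (O-arylation, then intramolecular acyl substitution) and the O–H insertion of arynes into aliphatic alcohols; their union on an aliphatic β-hydroxy amide to give a chroman-4-one is the new element. Each pyranone ring closes by 6-exo-trig attack of the aryl carbanion on the amide carbonyl. No stereocentre is formed or broken: the C–O and C–C(=O) bonds at the four centres of 5 stay intact, so the syn,syn all-R tetrad is carried with retention into the 2,3-cis/2′,3′-cis all-R bichromanone. The step needs regioselective aryne attack, which the inductive effect of the 3-benzyloxy group should secure (attack at the distal aryne carbon, as the aryne distortion model predicts), and acylation faster than protonation of the aryl anion, γ-lactonisation of the alkoxide or seven-membered closure onto the γ-amide, which the six-membered transition state, the aprotic medium and the low reactivity of the tertiary amide towards alkoxides should secure; mild fluoride at or below room temperature is chosen so that C3–H of the new ketones is not epimerised.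

Step 7
Reactants: 13 (2R,2′R,3R,3′R)-5,5′,7,7′-tetrakis(benzyloxy)-2,2′-bis(4-methoxyphenyl)-[3,3′-bichromane]-4,4′-dione
Product: 14 (2R,2′R,3R,3′R)-5,5′,7,7′-tetrahydroxy-2,2′-bis(4-methoxyphenyl)-[3,3′-bichromane]-4,4′-dione
Conditions: H2 (1 atm), 10 % Pd/C, EtOAc/THF, rt
Reagents that add atoms: none
Why: Catalytic hydrogenolysis of the four aryl benzyl ethers is neutral, so neither C3–H epimerisation nor retro-oxa-Michael opening of the cis-flavanone rings is expected, and the reaction is stopped once 13 is consumed to spare the benzylic C2–O1 bonds.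

Step 8
Reactants: 14 (2R,2′R,3R,3′R)-5,5′,7,7′-tetrahydroxy-2,2′-bis(4-methoxyphenyl)-[3,3′-bichromane]-4,4′-dione
Product: 15 (2R,2′R,3R,3′R)-5,5′,7-trihydroxy-7′-methoxy-2,2′-bis(4-methoxyphenyl)-[3,3′-bichromane]-4,4′-dione (CNP0184936.2)
Conditions: TMSCHN2 (1.0 equiv, slow addition), CH2Cl2/MeOH (4:1), 0 °C
Reagents that add atoms: trimethylsilyldiazomethane, C[Si](C)(C)C=[N+]=[N-]
Why: Base-free O-methylation of a phenol by a diazoalkane takes only the acidic free 7-hydroxyls (the 5-hydroxyls are held in hydrogen bonds to the C4 carbonyls), the two 7-OH groups of C2-symmetric 14 are homotopic so either gives 15, and the mono-ether should be the main component of the statistical mixture, with recovered 14 recycled.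

**Compound list**

1 | ethyl 3-(4-methoxyphenyl)-3-oxopropanoate | CCOC(=O)CC(=O)c1ccc(OC)cc1 | starting material
2 | diethyl 2,3-bis(4-methoxybenzoyl)butanedioate (diastereomer mixture, centres labile) | CCOC(=O)C(C(=O)c1ccc(OC)cc1)C(C(=O)OCC)C(=O)c1ccc(OC)cc1 | intermediate
3 | diethyl (2R,3R)-2,3-bis[(R)-hydroxy(4-methoxyphenyl)methyl]butanedioate (formed in the flask) | CCOC(=O)[C@@H]([C@@H](O)c1ccc(OC)cc1)[C@@H](C(=O)OCC)[C@@H](O)c1ccc(OC)cc1 | intermediate
4 | (3R,3aR,6R,6aR)-3,6-bis(4-methoxyphenyl)tetrahydro-1H,3H-furo[3,4-c]furan-1,4-dione (cis-fused, both aryl groups exo) | O=C1O[C@@H](c2ccc(OC)cc2)[C@@H]3C(=O)O[C@@H](c4ccc(OC)cc4)[C@H]13 | intermediate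
5 | (2R,3R)-2,3-bis[(R)-hydroxy(4-methoxyphenyl)methyl]-N1,N4-dimethoxy-N1,N4-dimethylbutanediamide | CON(C)C(=O)[C@@H]([C@@H](O)c1ccc(OC)cc1)[C@@H](C(=O)N(C)OC)[C@@H](O)c1ccc(OC)cc1 | intermediate
6 | 3,5-bis(benzyloxy)phenol | Oc1cc(OCc2ccccc2)cc(OCc2ccccc2)c1 | starting material
7 | 3,5-bis(benzyloxy)-2-bromophenol | Oc1cc(OCc2ccccc2)cc(OCc2ccccc2)c1Br | intermediate
8 | [3,5-bis(benzyloxy)-2-bromophenoxy]trimethylsilane (formed in the flask) | C[Si](C)(C)Oc1cc(OCc2ccccc2)cc(OCc2ccccc2)c1Br | intermediate
9 | lithium 3,5-bis(benzyloxy)-2-(trimethylsilyl)phenoxide (formed in the flask) | [Li+].[O-]c1cc(OCc2ccccc2)cc(OCc2ccccc2)c1[Si](C)(C)C | intermediate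
10 | 3,5-bis(benzyloxy)-2-(trimethylsilyl)phenyl trifluoromethanesulfonate | C[Si](C)(C)c1c(OCc2ccccc2)cc(OCc2ccccc2)cc1OS(=O)(=O)C(F)(F)F | intermediate
11 | 3,5-bis(benzyloxy)benzyne (1,2-didehydro; formed in the flask) | C1#CC(OCc2ccccc2)=CC(OCc2ccccc2)=C1 | intermediate
12 | (2R,3R)-2-[(2R,3R)-5,7-bis(benzyloxy)-2-(4-methoxyphenyl)-4-oxo-3,4-dihydro-2H-chromen-3-yl]-3-hydroxy-N-methoxy-3-(4-methoxyphenyl)-N-methylpropanamide (formed in the flask) | COc1ccc([C@@H]2Oc3cc(OCc4ccccc4)cc(OCc4ccccc4)c3C(=O)[C@@H]2[C@@H](C(=O)N(C)OC)[C@@H](O)c2ccc(OC)cc2)cc1 | intermediate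
13 | (2R,2′R,3R,3′R)-5,5′,7,7′-tetrakis(benzyloxy)-2,2′-bis(4-methoxyphenyl)-[3,3′-bichromane]-4,4′-dione | COc1ccc([C@@H]2Oc3cc(OCc4ccccc4)cc(OCc4ccccc4)c3C(=O)[C@@H]2[C@H]2C(=O)c3c(OCc4ccccc4)cc(OCc4ccccc4)cc3O[C@H]2c2ccc(OC)cc2)cc1 | intermediate
14 | (2R,2′R,3R,3′R)-5,5′,7,7′-tetrahydroxy-2,2′-bis(4-methoxyphenyl)-[3,3′-bichromane]-4,4′-dione | COc1ccc([C@@H]2Oc3cc(O)cc(O)c3C(=O)[C@@H]2[C@H]2C(=O)c3c(O)cc(O)cc3O[C@H]2c2ccc(OC)cc2)cc1 | intermediate
15 | (2R,2′R,3R,3′R)-5,5′,7-trihydroxy-7′-methoxy-2,2′-bis(4-methoxyphenyl)-[3,3′-bichromane]-4,4′-dione | COc1ccc([C@@H]2Oc3cc(O)cc(O)c3C(=O)[C@@H]2[C@H]2C(=O)c3c(O)cc(OC)cc3O[C@H]2c2ccc(OC)cc2)cc1 | target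

**Totals.** Total step count: 8. Longest linear sequence: 6 steps (steps 1, 2, 3, 6, 7, 8); the aryne precursor (steps 4 and 5) joins at step 6.

**Steps most likely to fail, with fallbacks**

Step 6 (Proposed new method). The aryl anion may be protonated before it reaches the amide, leaving plain aryl ethers. The alkoxide may also lactonise back onto the γ-amide with loss of the amine, or fluoride may epimerise C3 of the chromanones once they have formed. The fallback makes the two bonds in separate, known steps and sets out from 5. Both hydroxyls are silylated (TBSOTf, 2,6-lutidine, CH2Cl2) to the bis(tert-butyldimethylsilyl ether) F1. [2,4-Bis(benzyloxy)-6-fluorophenyl]lithium, generated from 1,5-bis(benzyloxy)-2-bromo-3-fluorobenzene and n-BuLi in THF at −78 °C, is added to both Weinreb amides (Weinreb ketone synthesis, C4–C4a bonds) to give the bis(2-fluoroaryl ketone) F2. HF·pyridine in THF removes the silyl groups to give the diol F3. Cs2CO3 in DMF at rt then closes both rings by intramolecular SNAr displacement of the fluoride ortho to each ketone (O1–C8a bonds, retention at C2 and C2′), which comes back to the route at 13.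

Step 2. The dynamic kinetic resolution may give the anti instead of the syn arrangement, or the second reduction may be mismatched to the first-formed lactone. Either leaves hydroxy esters that cannot close to the cis-fused dilactone. The fallback sets out from 2 and gives up catalytic asymmetric induction. Chelation-controlled syn reduction with Zn(BH4)2 (Et2O, −20 °C) and PPTS-mediated lactonisation should give the racemic exo,exo dilactone, that is 4 together with its enantiomer, the (3S,3aS,6S,6aS)-dilactone F4. Preparative chromatography on a chiral stationary phase (amylose tris(3,5-dimethylphenylcarbamate), CO2/MeOH) separates the two and comes back to the route at 4.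

Step 8. The second 7-hydroxyl is methylated at the same rate as the first, so over-methylation to the 7,7′-dimethyl ether runs alongside formation of 15 and caps the conversion to mono-ether. The fallback differentiates the halves before ring A is attached and sets out from 4.
- One equivalent of the aluminium amide of step 3 at −20 °C opens only one lactone (the strained bicyclic bis-lactone should react faster than the monolactone) to give the hydroxy amide lactone F5.
- TBSOTf/2,6-lutidine gives the silyl ether F6.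
- Excess aluminium amide opens the second lactone to the mono-silylated diamide alcohol F7.
- Annulation of its free hydroxyl with 10 under the conditions of step 6 at 0 °C gives the silylated monochromanone F8.
- HF·pyridine gives 12, now isolated.
- A second annulation with 3,5-dimethoxy-2-(trimethylsilyl)phenyl trifluoromethanesulfonate and KF/18-crown-6 gives the mixed bichromanone F9.
- Hydrogenolysis as in step 7 gives the 5,7-dihydroxy-5′,7′-dimethoxy compound F10.
- BCl3 (CH2Cl2, −78 → 0 °C) cleaves only the methyl ether peri to the C4′ carbonyl (chelation-directed demethylation), which comes back to the route at 15.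

Further compounds
F1 | step 6 | (2R,3R)-2,3-bis[(R)-[(tert-butyldimethylsilyl)oxy](4-methoxyphenyl)methyl]-N1,N4-dimethoxy-N1,N4-dimethylbutanediamide | CON(C)C(=O)[C@@H]([C@@H](O[Si](C)(C)C(C)(C)C)c1ccc(OC)cc1)[C@@H](C(=O)N(C)OC)[C@@H](O[Si](C)(C)C(C)(C)C)c1ccc(OC)cc1
F2 | step 6 | (2R,3R)-1,4-bis[2,4-bis(benzyloxy)-6-fluorophenyl]-2,3-bis[(R)-[(tert-butyldimethylsilyl)oxy](4-methoxyphenyl)methyl]butane-1,4-dione | O=C(c1c(F)cc(OCc2ccccc2)cc1OCc1ccccc1)[C@@H]([C@@H](O[Si](C)(C)C(C)(C)C)c1ccc(OC)cc1)[C@@H](C(=O)c1c(F)cc(OCc2ccccc2)cc1OCc1ccccc1)[C@@H](O[Si](C)(C)C(C)(C)C)c1ccc(OC)cc1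
F3 | step 6 | (2R,3R)-1,4-bis[2,4-bis(benzyloxy)-6-fluorophenyl]-2,3-bis[(R)-hydroxy(4-methoxyphenyl)methyl]butane-1,4-dione | O=C(c1c(F)cc(OCc2ccccc2)cc1OCc1ccccc1)[C@@H]([C@@H](O)c1ccc(OC)cc1)[C@@H](C(=O)c1c(F)cc(OCc2ccccc2)cc1OCc1ccccc1)[C@@H](O)c1ccc(OC)cc1
F4 | step 2 | (3S,3aS,6S,6aS)-3,6-bis(4-methoxyphenyl)tetrahydro-1H,3H-furo[3,4-c]furan-1,4-dione | O=C1O[C@H](c2ccc(OC)cc2)[C@H]3C(=O)O[C@H](c4ccc(OC)cc4)[C@@H]13
F5 | step 8 | (2R,3R,4R)-4-[(R)-hydroxy(4-methoxyphenyl)methyl]-N-methoxy-2-(4-methoxyphenyl)-N-methyl-5-oxooxolane-3-carboxamide | CON(C)C(=O)[C@H]1[C@H](c2ccc(OC)cc2)OC(=O)[C@H]1[C@@H](O)c1ccc(OC)cc1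
F6 | step 8 | (2R,3R,4R)-4-[(R)-[(tert-butyldimethylsilyl)oxy](4-methoxyphenyl)methyl]-N-methoxy-2-(4-methoxyphenyl)-N-methyl-5-oxooxolane-3-carboxamide | CON(C)C(=O)[C@H]1[C@H](c2ccc(OC)cc2)OC(=O)[C@H]1[C@@H](O[Si](C)(C)C(C)(C)C)c1ccc(OC)cc1
F7 | step 8 | (2R,3R)-2-[(R)-hydroxy(4-methoxyphenyl)methyl]-3-[(R)-[(tert-butyldimethylsilyl)oxy](4-methoxyphenyl)methyl]-N1,N4-dimethoxy-N1,N4-dimethylbutanediamide | CON(C)C(=O)[C@@H]([C@@H](O)c1ccc(OC)cc1)[C@@H](C(=O)N(C)OC)[C@@H](O[Si](C)(C)C(C)(C)C)c1ccc(OC)cc1
F8 | step 8 | (2R,3R)-2-[(2R,3R)-5,7-bis(benzyloxy)-2-(4-methoxyphenyl)-4-oxo-3,4-dihydro-2H-chromen-3-yl]-3-[(tert-butyldimethylsilyl)oxy]-N-methoxy-3-(4-methoxyphenyl)-N-methylpropanamide | COc1ccc([C@@H]2Oc3cc(OCc4ccccc4)cc(OCc4ccccc4)c3C(=O)[C@@H]2[C@@H](C(=O)N(C)OC)[C@@H](O[Si](C)(C)C(C)(C)C)c2ccc(OC)cc2)cc1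
F9 | step 8 | (2R,2′R,3R,3′R)-5,7-bis(benzyloxy)-5′,7′-dimethoxy-2,2′-bis(4-methoxyphenyl)-[3,3′-bichromane]-4,4′-dione | COc1ccc([C@@H]2Oc3cc(OCc4ccccc4)cc(OCc4ccccc4)c3C(=O)[C@@H]2[C@H]2C(=O)c3c(OC)cc(OC)cc3O[C@H]2c2ccc(OC)cc2)cc1
F10 | step 8 | (2R,2′R,3R,3′R)-5,7-dihydroxy-5′,7′-dimethoxy-2,2′-bis(4-methoxyphenyl)-[3,3′-bichromane]-4,4′-dione | COc1ccc([C@@H]2Oc3cc(O)cc(O)c3C(=O)[C@@H]2[C@H]2C(=O)c3c(OC)cc(OC)cc3O[C@H]2c2ccc(OC)cc2)cc1
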